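Put the same charge of X through the two vessels below and see how much of the product is still Q when it is read.

| flask | X | remark | time |
|---|---|---|---|
| birch | 0.45 M | one stirred flow tank at steady state, fed with the mixture as stated, mean residence time 40 min |  |
| ash | 0.45 M | everything together in a closed stirred flask, run for 40 min | 40 min |

    X → G (k1 = 0.060 /s)
    X ⇌ D (K2 = 0.70, k2 = 7.9 × 10⁻⁴ /s)
    G → L (k3 = 0.0015 /s)
    D → J (k4 = 0.0027 /s)
    L → Q (k5 = 0.0015 /s)
    Q ⇌ Z (K6 = 1.8, k6 = 1.4 × 10⁻⁴ /s)

* the set-up with the highest share of Q in all that became Q or J or Z, at the outlet or at the end ("none" if the first two lie within 2 percentage points) (birch / ash / none)
* share of Q in all that became Q or J or Z, at the outlet or at the end, birch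
* share of Q in all that became Q or J or Z, at the outlet or at the end, ash

Two chemists dispute this. The first looks at the last step: Q and Z are joined by an equilibrium of constant 1.8, so Q should hold 35.7 % of the pair in either vessel, and the answer is "none".

The second chemist, whose side I take, looks at the clock. The half-life of X by step 1 alone, 0.19 min, is much shorter than the 7.7 min of G by step 3 alone. X goes towards D with hardly any of its rate towards G, so I leave J out. What comes through L then follows two first-order steps of equal constant.

In ash, by my curve, 87.4 % of the charge has passed L by 40 min. The area under the curve divided by that height gives a mean age of 22.3 min. Multiplied by the forward constant of step 6, this gives 0.187. I call this the age number, the forward rate constant from Q to Z times the mean age of what has passed L, and I take it as my estimate of Z over Q.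

In birch the outflow takes a molecule regardless of its past, so the mean age is the residence time, 40 min, and the age number is 0.336, larger than in ash. The relaxation half-life of 53.0 min in ash is longer than the mean age there, so I do not expect equilibrium. Taking Q's share as one over one plus the age number, I commit to ash, with 74.9 % for birch and 84.2 % for ash.

The forecast sides with the second chemist, giving ash, with 76.9 % for birch and 83.4 % for ash, on the ground that in the flask “its Q forms late and has little time to convert to Z”; its two figures lie closer together than mine.

The simulation gives ash, with 76.9 % for birch and 83.4 % for ash, so my birch figure was low and my ash figure high.

In ash at 40.0 min, Z over Q reads 0.186 against an age number of 0.187, and the mean age of 22.3 min stays below the relaxation half-life of 53.0 min, which is kinetic control. Read at 1.0 h, the same flask has an age number of 0.330, and Z over Q reads 0.335. The first chemist's region lies later: at 400 min, ash stands at 35.9 %, against the 35.7 % of the Q and Z pair at equilibrium.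

(Its constants were drawn at random within sensible limits; no experiment stands behind them.)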